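**Strategy**

The five-membered ring of the indane is closed last, between the alkylidene carbon C-1 and C-2, the benzylic CH bearing the 3,5-dihydroxyphenyl ring. The key step exploits that C-2 is a benzylic radical site next to the C-3 stereocentre and that C-1, on C-7a of the benzo ring, is a styrene carbon and so an alkyne carbon in disguise. The precursor is an open-chain secondary benzylic nitro compound with C-3 set and a diarylalkyne on the ortho carbon. The nitro group activates the asymmetric arylation that sets C-3, allows arylation of C-2 and then leaves: tin-mediated C–N homolysis gives the C-2 radical, which closes 5-exo-dig and sets C-2 trans to C-3.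

Key step: step 7

Remark (numbering): indane numbering is used throughout; C-1 is the alkylidene carbon, C-2 carries the 3,5-dioxygenated ring, C-3 the guaiacyl ring, C-3a and C-7a are the ring-fusion carbons.
Remark (assumption): hydrogen transfer to the vinyl radical in step 7 is assumed to occur mainly on the side of C-2, giving the (Z)-alkene; step 8 makes the route independent of this sense.
Remark (assumption): compounds 1, 6 and 8 are taken as purchasable.

**Route**

Step 1
Reactants: 1 1-bromo-3,5-bis(benzyloxy)benzene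
Product: 3 2-bromo-4,6-bis(benzyloxy)benzaldehyde, via iminium chloride 2 (not isolated)
Conditions: POCl3 (1.5 equiv), DMF, 0 to 80 °C; then ice/H2O
Reagents that add atoms: N,N-dimethylformamide CN(C)C=O (formyl carbon); water O (aldehyde oxygen)
Why: Vilsmeier–Haack formylation; the position next to bromine is para to one benzyloxy group and ortho to the other, and less hindered than the site between the two ethers, so formylation should occur there and the iminium salt is hydrolysed on work-up.

Step 2
Reactants: 3 2-bromo-4,6-bis(benzyloxy)benzaldehyde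
Product: 5 1-bromo-3,5-bis(benzyloxy)-2-[(E)-2-nitroethenyl]benzene, via nitroaldol 4 (not isolated)
Conditions: MeNO2, NH4OAc, AcOH, 100 °C
Reagents that add atoms: nitromethane C[N+](=O)[O-]
Why: Henry (nitroaldol) condensation; the nitroaldol dehydrates under the ammonium acetate conditions to the conjugated nitroalkene, whose (E) geometry is the thermodynamic one.

Step 3
Reactants: 5 1-bromo-3,5-bis(benzyloxy)-2-[(E)-2-nitroethenyl]benzene; 6 [4-(benzyloxy)-3-methoxyphenyl]boronic acid
Product: 7 1-bromo-3,5-bis(benzyloxy)-2-[(1S)-1-[4-(benzyloxy)-3-methoxyphenyl]-2-nitroethyl]benzene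
Conditions: [RhCl(C2H4)2]2 (2.5 mol%), chiral diene Ph-bod* (5.5 mol%, the antipode that delivers aryl to the Si face of C-β), aq. KOH (10 mol%), dioxane/H2O, 30–40 °C
Reagents that add atoms: none
Why: Hayashi–Miyaura rhodium-catalysed asymmetric conjugate addition of an arylboronic acid to a nitroalkene; the aryl–Rh(I)–diene complex carbometalates the Si face of C-β (C-α > aryl > H), which gives the (S) centre (the future C-3), and the aryl bromide and benzyl ethers are inert to Rh(I).

Step 4
Reactants: 8 4-(benzyloxy)-3-methoxybenzaldehyde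
Product: 9 1-(benzyloxy)-4-ethynyl-2-methoxybenzene
Conditions: dimethyl (1-diazo-2-oxopropyl)phosphonate, K2CO3, MeOH, 0 °C to rt
Reagents that add atoms: dimethyl (1-diazo-2-oxopropyl)phosphonate COP(=O)(OC)C(=[N+]=[N-])C(C)=O (terminal alkyne carbon)
Why: Seyferth–Gilbert homologation with the Ohira–Bestmann reagent; methanolysis releases the diazomethylphosphonate anion, which converts the non-enolisable aldehyde into the terminal alkyne through the alkylidene carbene and a 1,2-hydrogen shift.

Step 5
Reactants: 7 1-bromo-3,5-bis(benzyloxy)-2-[(1S)-1-[4-(benzyloxy)-3-methoxyphenyl]-2-nitroethyl]benzene; 9 1-(benzyloxy)-4-ethynyl-2-methoxybenzene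
Product: 10 1,5-bis(benzyloxy)-2-[(1S)-1-[4-(benzyloxy)-3-methoxyphenyl]-2-nitroethyl]-3-{[4-(benzyloxy)-3-methoxyphenyl]ethynyl}benzene
Conditions: Pd(PhCN)2Cl2 (3 mol%), P(t-Bu)3 (6 mol%), CuI (2 mol%), i-Pr2NH, dioxane, rt
Reagents that add atoms: none
Why: Sonogashira coupling; the bulky electron-rich phosphine allows oxidative addition to the ortho-substituted bromide at room temperature, copper acetylide transfer is faster than any reaction of the weakly acidic nitroalkane, and the C–H at the stereocentre is not acidic enough to epimerise.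

Step 6
Reactants: 10 1,5-bis(benzyloxy)-2-[(1S)-1-[4-(benzyloxy)-3-methoxyphenyl]-2-nitroethyl]-3-{[4-(benzyloxy)-3-methoxyphenyl]ethynyl}benzene; 1 1-bromo-3,5-bis(benzyloxy)benzene
Product: 11 1,5-bis(benzyloxy)-2-[(1S,2RS)-2-[3,5-bis(benzyloxy)phenyl]-1-[4-(benzyloxy)-3-methoxyphenyl]-2-nitroethyl]-3-{[4-(benzyloxy)-3-methoxyphenyl]ethynyl}benzene
Conditions: Pd2(dba)3 (2.5 mol%), t-BuXPhos (6 mol%), Cs2CO3 (1.2 equiv), DME, 50 °C
Reagents that add atoms: none
Why: palladium-catalysed α-arylation of a nitroalkane (nitronate cross-coupling); the bulky biaryl phosphine favours C–C reductive elimination and stops a second arylation, and the new nitro-bearing centre may form as both epimers because it becomes planar in step 7.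

Step 7
Reactants: 11 1,5-bis(benzyloxy)-2-[(1S,2RS)-2-[3,5-bis(benzyloxy)phenyl]-1-[4-(benzyloxy)-3-methoxyphenyl]-2-nitroethyl]-3-{[4-(benzyloxy)-3-methoxyphenyl]ethynyl}benzene
Product: 12 (1Z,2S,3S)-4,6-bis(benzyloxy)-2-[3,5-bis(benzyloxy)phenyl]-3-[4-(benzyloxy)-3-methoxyphenyl]-1-{[4-(benzyloxy)-3-methoxyphenyl]methylidene}-2,3-dihydro-1H-indene (expected main geometric isomer; any (E)-isomer is carried into step 8)
Conditions: Bu3SnH (1.5 equiv, syringe pump, 6 h), ACCN (0.3 equiv), PhMe (0.01 M), 110 °C
Reagents that add atoms: none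
Why: Bu3Sn• adds to a nitro oxygen and the stannyloxy nitroxide fragments at the weak benzylic C–N bond, so the nitro group that built the precursor leaves as Bu3SnONO and C-2 becomes a benzylic radical. This radical adds to the alkyne carbon on C-7a in a 5-exo-dig closure (the 6-endo mode would give a non-stabilised cyclic vinyl radical), and the linear α-aryl vinyl radical is quenched by Bu3SnH, which carries the chain; the closest known reaction type is the tin hydride-mediated denitrative radical cyclisation of nitro compounds onto alkenes and alkynes. The new stereocentre C-2 is controlled by C-3: in the transition state the aryl group on the planar radical carbon avoids eclipsing the aryl group on C-3, so the trans-2,3 product (2S,3S) should prevail, and both C-2 epimers of 11 converge on the same radical. The step needs ring closure to outrun direct reduction of the C-2 radical, which the slow hydrogen abstraction of benzylic radicals from stannane, high dilution and slow addition secure, and it needs C–N rather than N–O fragmentation, which the benzylic position secures. Hydrogen transfer to the vinyl radical is expected on the less hindered side, next to C-2 and away from the peri C-7–H, so the alkene should emerge mainly as the (Z)-isomer, which step 8 corrects.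

Step 8
Reactants: 12 (1Z,2S,3S)-4,6-bis(benzyloxy)-2-[3,5-bis(benzyloxy)phenyl]-3-[4-(benzyloxy)-3-methoxyphenyl]-1-{[4-(benzyloxy)-3-methoxyphenyl]methylidene}-2,3-dihydro-1H-indene
Product: 13 (1E,2S,3S)-4,6-bis(benzyloxy)-2-[3,5-bis(benzyloxy)phenyl]-3-[4-(benzyloxy)-3-methoxyphenyl]-1-{[4-(benzyloxy)-3-methoxyphenyl]methylidene}-2,3-dihydro-1H-indene
Conditions: I2 (5 mol%), PhMe, visible light, rt
Reagents that add atoms: none
Why: iodine-atom-catalysed alkene isomerisation; reversible addition of I• gives a benzylic radical that rotates and loses I•, which should lead to the thermodynamically favoured (E)-isomer, in which the aryl group lies next to the sp3 C-2 and not against the peri C-7–H; the stereocentres are untouched because I• does not abstract C–H.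

Step 9
Reactants: 13 (1E,2S,3S)-4,6-bis(benzyloxy)-2-[3,5-bis(benzyloxy)phenyl]-3-[4-(benzyloxy)-3-methoxyphenyl]-1-{[4-(benzyloxy)-3-methoxyphenyl]methylidene}-2,3-dihydro-1H-indene
Product: 14 gnetulin, (1E,2S,3S)-2-(3,5-dihydroxyphenyl)-3-(4-hydroxy-3-methoxyphenyl)-1-[(4-hydroxy-3-methoxyphenyl)methylidene]-2,3-dihydro-1H-indene-4,6-diol
Conditions: BCl3 (CH2Cl2, 3 equiv per ether), pentamethylbenzene (18 equiv), CH2Cl2, −78 °C; then MeOH
Reagents that add atoms: none
Why: Lewis acid debenzylation with pentamethylbenzene as a non-basic cation scavenger; at −78 °C the six benzyl ethers should be cleaved while the two aryl methyl ethers and the trisubstituted styrene are left, and the scavenger captures the benzyl cations before they alkylate the electron-rich rings.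

**Compound list**

1 | 1-bromo-3,5-bis(benzyloxy)benzene | Brc1cc(OCc2ccccc2)cc(OCc2ccccc2)c1 | starting material
2 | N-[2-bromo-4,6-bis(benzyloxy)benzylidene]-N-methylmethanaminium chloride (iminium chloride) | C[N+](C)=Cc1c(Br)cc(OCc2ccccc2)cc1OCc1ccccc1.[Cl-] | intermediate (not isolated)
3 | 2-bromo-4,6-bis(benzyloxy)benzaldehyde | O=Cc1c(Br)cc(OCc2ccccc2)cc1OCc1ccccc1 | intermediate
4 | 1-[2-bromo-4,6-bis(benzyloxy)phenyl]-2-nitroethanol (racemic nitroaldol) | OC(C[N+](=O)[O-])c1c(Br)cc(OCc2ccccc2)cc1OCc1ccccc1 | intermediate (not isolated)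
5 | 1-bromo-3,5-bis(benzyloxy)-2-[(E)-2-nitroethenyl]benzene | [O-][N+](=O)/C=C/c1c(Br)cc(OCc2ccccc2)cc1OCc1ccccc1 | intermediate
6 | [4-(benzyloxy)-3-methoxyphenyl]boronic acid | COc1cc(B(O)O)ccc1OCc1ccccc1 | starting material
7 | 1-bromo-3,5-bis(benzyloxy)-2-[(1S)-1-[4-(benzyloxy)-3-methoxyphenyl]-2-nitroethyl]benzene | [O-][N+](=O)C[C@@H](c1ccc(OCc2ccccc2)c(OC)c1)c1c(Br)cc(OCc2ccccc2)cc1OCc1ccccc1 | intermediate
8 | 4-(benzyloxy)-3-methoxybenzaldehyde | COc1cc(C=O)ccc1OCc1ccccc1 | starting material
9 | 1-(benzyloxy)-4-ethynyl-2-methoxybenzene | C#Cc1ccc(OCc2ccccc2)c(OC)c1 | intermediate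
10 | 1,5-bis(benzyloxy)-2-[(1S)-1-[4-(benzyloxy)-3-methoxyphenyl]-2-nitroethyl]-3-{[4-(benzyloxy)-3-methoxyphenyl]ethynyl}benzene | [O-][N+](=O)C[C@@H](c1ccc(OCc2ccccc2)c(OC)c1)c1c(C#Cc2ccc(OCc3ccccc3)c(OC)c2)cc(OCc2ccccc2)cc1OCc1ccccc1 | intermediate
11 | 1,5-bis(benzyloxy)-2-[(1S,2RS)-2-[3,5-bis(benzyloxy)phenyl]-1-[4-(benzyloxy)-3-methoxyphenyl]-2-nitroethyl]-3-{[4-(benzyloxy)-3-methoxyphenyl]ethynyl}benzene | [O-][N+](=O)C(c1cc(OCc2ccccc2)cc(OCc2ccccc2)c1)[C@@H](c1ccc(OCc2ccccc2)c(OC)c1)c1c(C#Cc2ccc(OCc3ccccc3)c(OC)c2)cc(OCc2ccccc2)cc1OCc1ccccc1 | intermediate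
12 | (1Z,2S,3S)-4,6-bis(benzyloxy)-2-[3,5-bis(benzyloxy)phenyl]-3-[4-(benzyloxy)-3-methoxyphenyl]-1-{[4-(benzyloxy)-3-methoxyphenyl]methylidene}-2,3-dihydro-1H-indene | COc1cc(/C=C2\c3cc(OCc4ccccc4)cc(OCc4ccccc4)c3[C@H](c3ccc(OCc4ccccc4)c(OC)c3)[C@H]2c2cc(OCc3ccccc3)cc(OCc3ccccc3)c2)ccc1OCc1ccccc1 | intermediate
13 | (1E,2S,3S)-4,6-bis(benzyloxy)-2-[3,5-bis(benzyloxy)phenyl]-3-[4-(benzyloxy)-3-methoxyphenyl]-1-{[4-(benzyloxy)-3-methoxyphenyl]methylidene}-2,3-dihydro-1H-indene | COc1cc(/C=C2/c3cc(OCc4ccccc4)cc(OCc4ccccc4)c3[C@H](c3ccc(OCc4ccccc4)c(OC)c3)[C@H]2c2cc(OCc3ccccc3)cc(OCc3ccccc3)c2)ccc1OCc1ccccc1 | intermediate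
14 | gnetulin, (1E,2S,3S)-2-(3,5-dihydroxyphenyl)-3-(4-hydroxy-3-methoxyphenyl)-1-[(4-hydroxy-3-methoxyphenyl)methylidene]-2,3-dihydro-1H-indene-4,6-diol | COc1cc(/C=C2/c3cc(O)cc(O)c3[C@H](c3ccc(O)c(OC)c3)[C@H]2c2cc(O)cc(O)c2)ccc1O | target

**Step count and risks**

Total step count: 9. Longest linear sequence: 8 (steps 1, 2, 3, 5, 6, 7, 8, 9).

Steps most likely to fail:

Step 7. The C-2 radical may be reduced by the stannane before it closes the ring, the nitroxide may fragment at N–O instead of C–N, or the face selectivity at C-2 may be poor. The fallback sets out from 11 and removes the hydride donor from the ring closure. Palladium-catalysed syn-hydrostannation of the alkyne (Bu3SnH, PdCl2(PPh3)2, THF, 0 °C) should give the α-stannyl stilbene F1, with tin on the carbon next to the ortho-substituted ring. Heating F1 with ACCN in toluene then starts a hydride-free chain: Bu3Sn• removes the nitro group, the C-2 radical adds 5-exo-trig to the tin-bearing carbon, and the benzylic radical expels Bu3Sn•. This addition–fragmentation forms the alkene by elimination under thermodynamic control and comes back to the route at 13, so that 12 and step 8 are bypassed.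

Step 6. The aryl-palladium species may insert the alkyne, or the nitronate may attack the palladium-bound alkyne, in competition with the C–C coupling. The fallback sets out from 1 and 7 and changes the order of events so that no alkyne is present during the arylation. Copper-catalysed halogen exchange on 1 (NaI, CuI, N,N'-dimethylethylenediamine, dioxane, 110 °C) gives 1,3-bis(benzyloxy)-5-iodobenzene F2. F2 is coupled with the nitronate of 7 under the conditions of step 6 at 40 °C, where oxidative addition to the unhindered iodide should be much faster than to the ortho-substituted bromide of 7, giving the bromo nitro compound F3. Sonogashira coupling of F3 with 9 under the conditions of step 5 comes back to the route at 11.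

Step 3. Carbometalation at the congested β-carbon, flanked by two ortho substituents, may be slow, so that protodeboronation of 6 and base-induced decay of the nitroalkene compete, or the facial discrimination may be low. The fallback sets out from 5 and replaces the catalytic asymmetric step by resolution. The Grignard reagent [4-(benzyloxy)-3-methoxyphenyl]magnesium bromide F4 is made from purchased 1-(benzyloxy)-4-bromo-2-methoxybenzene and Mg in THF. It is added to 5 at −78 °C, followed by cold 1 M HCl, to give the racemic nitro compound F5. Preparative HPLC of F5 on a chiral stationary phase gives the (S)-enantiomer and comes back to the route at 7.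

**Further compounds**

F1 | step 7 | tributyl{(E)-1-[3,5-bis(benzyloxy)-2-[(1S,2RS)-2-[3,5-bis(benzyloxy)phenyl]-1-[4-(benzyloxy)-3-methoxyphenyl]-2-nitroethyl]phenyl]-2-[4-(benzyloxy)-3-methoxyphenyl]ethenyl}stannane (α-stannyl stilbene, Sn and vinyl H cis) | CCCC[Sn](CCCC)(CCCC)/C(=C/c1ccc(OCc2ccccc2)c(OC)c1)c1cc(OCc2ccccc2)cc(OCc2ccccc2)c1[C@H](c1ccc(OCc2ccccc2)c(OC)c1)C(c1cc(OCc2ccccc2)cc(OCc2ccccc2)c1)[N+](=O)[O-]
F2 | step 6 | 1,3-bis(benzyloxy)-5-iodobenzene | Ic1cc(OCc2ccccc2)cc(OCc2ccccc2)c1
F3 | step 6 | 1-bromo-3,5-bis(benzyloxy)-2-[(1S,2RS)-2-[3,5-bis(benzyloxy)phenyl]-1-[4-(benzyloxy)-3-methoxyphenyl]-2-nitroethyl]benzene | [O-][N+](=O)C(c1cc(OCc2ccccc2)cc(OCc2ccccc2)c1)[C@@H](c1ccc(OCc2ccccc2)c(OC)c1)c1c(Br)cc(OCc2ccccc2)cc1OCc1ccccc1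
F4 | step 3 | [4-(benzyloxy)-3-methoxyphenyl]magnesium bromide | COc1cc([Mg]Br)ccc1OCc1ccccc1
F5 | step 3 | racemic 1-bromo-3,5-bis(benzyloxy)-2-[1-[4-(benzyloxy)-3-methoxyphenyl]-2-nitroethyl]benzene | [O-][N+](=O)CC(c1ccc(OCc2ccccc2)c(OC)c1)c1c(Br)cc(OCc2ccccc2)cc1OCc1ccccc1
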